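## Retrosynthetic overview

1. Dichamanetin ⇒ (S)-pinocembrin + 2 × 2-hydroxybenzyl alcohol (double ortho-quinone-methide Friedel–Crafts benzylation at C6 and C8, done last).
2. (S)-Pinocembrin ⇒ an acyclic (S)-δ-hydroxy-diketo-dioxinone. Ring C and then ring A close in one pot: cyclodehydration to a dihydropyranone, then dioxinone → acylketene → 6π benzannulation.
3. Hydroxy-diketo-dioxinone ⇒ keto-dioxinone dianion + ethyl (S)-3-hydroxy-3-phenylpropanoate (crossed Claisen). The carbinol C–O bond becomes the C2–O1 bond and is never broken.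
4. Keto-dioxinone ⇒ 2,2,6-trimethyl-4H-1,3-dioxin-4-one + acetyl chloride (γ-acylation).
5. Ring order: ring C first, ring A second, in the same operation. Ring B and the two hydroxyphenyl rings are bought.

Assumption: ethyl (S)-3-hydroxy-3-phenylpropanoate (≥98% ee) is bought as a catalogue chiral building block.
Assumption: lithium enolates are treated as the deprotonated forms of their numbered parent compounds and carry no numbers of their own.

## Route

Step 1
Reactants: 1 2,2,6-trimethyl-4H-1,3-dioxin-4-one (2.0 equiv); 2 acetyl chloride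
Product: 3 2,2-dimethyl-6-(2-oxopropyl)-4H-1,3-dioxin-4-one
Conditions: LiN(SiMe3)2 (2.1 equiv), THF, −78 °C; then 2 (1.0 equiv), −78 → −40 °C; 1 M HCl
Reagents that add atoms: none
Why: γ-Deprotonation of the vinylogous ester gives the lithium dienolate, which is C-acylated at the exocyclic γ-carbon by acetyl chloride (Claisen-type γ-acylation of a dioxinone dienolate), the second equivalent of dienolate taking up the more acidic product proton; no stereocentre is formed.

Step 2
Reactants: 3 2,2-dimethyl-6-(2-oxopropyl)-4H-1,3-dioxin-4-one; 4 ethyl (3S)-3-hydroxy-3-phenylpropanoate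
Product: 5 6-[(6S)-6-hydroxy-2,4-dioxo-6-phenylhexyl]-2,2-dimethyl-4H-1,3-dioxin-4-one
Conditions: 3 (2.2 equiv), LiN(i-Pr)2 (4.4 equiv), THF, −78 → −40 °C; then 4 (1.0 equiv, pre-mixed with LiN(i-Pr)2, 1.0 equiv, THF, −78 °C), −78 → −20 °C; AcOH, −78 °C
Reagents that add atoms: none
Why: The dianion of 3 attacks the ester carbonyl of the lithium alkoxide of 4 through its terminal carbon in a crossed Claisen condensation (dianion acylation, as used to chain-extend unprotected β-hydroxy esters with lithium enolates), and the (S) carbinol centre of 4 is carried over unchanged because it has no acidic hydrogen and the product sits as a delocalised polyenolate that resists retro-aldol cleavage.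

Step 3
Reactants: 5 6-[(6S)-6-hydroxy-2,4-dioxo-6-phenylhexyl]-2,2-dimethyl-4H-1,3-dioxin-4-one
Product: 8 (2S)-5,7-dihydroxy-2-phenylchroman-4-one ((S)-pinocembrin), via dihydropyranone-dioxinone 6 (not isolated), via acylketene 7 (not isolated)
Conditions: (±)-camphorsulfonic acid (10 mol %), 4 Å MS, PhMe (0.01 M), 23 °C, 2 h; then 110 °C, 1 h
Reagents that add atoms: none
Why: Proposed new method: acid first cyclodehydrates the δ-hydroxy-β-diketone to the 2,3-dihydro-4H-pyran-4-one 6 (ring C; the carbinol oxygen is the nucleophile, so the C2–O bond is never broken and (S) is retained), which also turns the C8a oxygen into a ring ether that can no longer O-trap a ketene to a 2-pyrone; heating then expels acetone from the dioxinone by retro-[4+2] to give acylketene 7, whose enol is a dienylketene that closes ring A by 6π-electrocyclisation (equivalently C-acylation of the vinylogous-ester α-carbon C4a) and tautomerises to the phloroglucinol ring, with sieves holding back the water that would otherwise hydrolyse the ketene; the closest known reaction types are the acid cyclodehydration of aldol adducts of β-diketone dianions to dihydropyranones, the dioxinone-thermolysis/late-stage aromatisation route to resorcylates, and the final electrocyclisation of the Danheiser benzannulation.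

Step 4
Reactants: 8 (2S)-5,7-dihydroxy-2-phenylchroman-4-one; 9 2-hydroxybenzyl alcohol (2.5 equiv)
Product: 13 dichamanetin, via o-quinone methide 10 (not isolated), via 6-(2-hydroxybenzyl)pinocembrin 11 (not isolated), via 8-(2-hydroxybenzyl)pinocembrin 12 (not isolated)
Conditions: 9 (2.5 equiv), ZnCl2 (2.5 equiv), 1,4-dioxane, 23 °C
Reagents that add atoms: none
Why: ZnCl2 ionises the benzylic alcohol to o-quinone methide 10 (or its zinc-bound cation), which is attacked in turn by the two free nucleophilic positions C6 and C8 of the phloroglucinol ring in a double Friedel–Crafts (Michael-type) benzylation, and the base-free, mildly Lewis-acidic medium does not open the flavanone ring, so C2 stays (S).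

## Compound list

1 | 2,2,6-trimethyl-4H-1,3-dioxin-4-one | CC1=CC(=O)OC(C)(C)O1 | starting material
2 | acetyl chloride | CC(=O)Cl | starting material
3 | 2,2-dimethyl-6-(2-oxopropyl)-4H-1,3-dioxin-4-one | CC(=O)CC1=CC(=O)OC(C)(C)O1 | intermediate
4 | ethyl (3S)-3-hydroxy-3-phenylpropanoate | O[C@@H](CC(=O)OCC)c1ccccc1 | starting material
5 | 6-[(6S)-6-hydroxy-2,4-dioxo-6-phenylhexyl]-2,2-dimethyl-4H-1,3-dioxin-4-one | O[C@@H](CC(=O)CC(=O)CC1=CC(=O)OC(C)(C)O1)c1ccccc1 | intermediate
6 | (2S)-6-[(2,2-dimethyl-4-oxo-4H-1,3-dioxin-6-yl)methyl]-2-phenyl-2,3-dihydro-4H-pyran-4-one | O=C1C[C@@H](c2ccccc2)OC(CC2=CC(=O)OC(C)(C)O2)=C1 | intermediate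
7 | 4-[(2S)-4-oxo-2-phenyl-3,4-dihydro-2H-pyran-6-yl]but-1-ene-1,3-dione (acylketene) | O=C=CC(=O)CC1=CC(=O)C[C@@H](c2ccccc2)O1 | intermediate
8 | (2S)-5,7-dihydroxy-2-phenylchroman-4-one ((S)-pinocembrin) | O=C1C[C@@H](c2ccccc2)Oc2cc(O)cc(O)c21 | intermediate
9 | 2-hydroxybenzyl alcohol | OCc1ccccc1O | starting material
10 | 6-methylidenecyclohexa-2,4-dien-1-one (o-quinone methide) | C=C1C=CC=CC1=O | intermediate
11 | (2S)-5,7-dihydroxy-6-(2-hydroxybenzyl)-2-phenylchroman-4-one | O=C1C[C@@H](c2ccccc2)Oc2cc(O)c(Cc3ccccc3O)c(O)c21 | intermediate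
12 | (2S)-5,7-dihydroxy-8-(2-hydroxybenzyl)-2-phenylchroman-4-one | O=C1C[C@@H](c2ccccc2)Oc2c(Cc3ccccc3O)c(O)cc(O)c21 | intermediate
13 | dichamanetin, (2S)-5,7-dihydroxy-6,8-bis(2-hydroxybenzyl)-2-phenylchroman-4-one | O=C1C[C@@H](c2ccccc2)Oc2c(Cc3ccccc3O)c(O)c(Cc3ccccc3O)c(O)c21 | target

## Step count and risk

Total step count: 4. Longest linear sequence: 4 steps (1 → 3 → 5 → 8 → 13).

The three steps most likely to fail:

Step 3 (one-pot closure of ring C and ring A). The risks are that the ketene is lost to water or dimerises, or that the electrocyclisation is slow. The fallback sets out from 5 and comes back at 8. It separates the two ring closures and replaces the pericyclic ring-A closure by an ionic one. Compound 5 is cyclodehydrated with camphorsulfonic acid and 4 Å MS in CH2Cl2 at 23 °C, and dihydropyranone 6 is isolated. Compound 6 is then heated in PhMe at 110 °C with MeOH (5 equiv), so that acylketene 7 is trapped as methyl 3-oxo-4-[(2S)-4-oxo-2-phenyl-3,4-dihydro-2H-pyran-6-yl]butanoate F1. Ring A is closed by a magnesium-templated Dieckmann-type Claisen condensation, in which the dienolate of F1 attacks the ester through C4a (Mg(OMe)2, MeOH, 23 °C, then dilute HCl), giving 8. The ee should be checked by chiral HPLC, because this variant exposes the dihydropyranone to base.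

Step 2 (Claisen condensation on the unprotected hydroxy ester). The risks are low conversion of the alkoxide-bearing ester, α-deprotonation of 4, or retro-aldol loss. The fallback sets out from 4 and comes back at 5. The hydroxyl group is masked so that a neutral, more electrophilic ester is acylated. Compound 4 is silylated (TBSCl, imidazole, DMF, 23 °C) to ethyl (3S)-3-[(tert-butyldimethylsilyl)oxy]-3-phenylpropanoate F2. F2 is condensed with the dianion of 3 (LiN(i-Pr)2, THF, −78 → −20 °C) to give 6-[(6S)-6-[(tert-butyldimethylsilyl)oxy]-2,4-dioxo-6-phenylhexyl]-2,2-dimethyl-4H-1,3-dioxin-4-one F3. The silyl ether is removed with HF·pyridine in THF at 0 °C to give 5.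

Step 4 (double benzylation). The risks are mixtures of 11, 12 and 13, self-condensation of 9, and further benzylation on the new phenol rings. The fallback sets out from 8 and comes back at 13. It replaces the quinone-methide electrophile by a protected benzylic cation and adds a deprotection. Compound 8 is alkylated with commercial 2-(benzyloxy)benzyl alcohol (OCc1ccccc1OCc1ccccc1, 2.5 equiv) and Sc(OTf)3 (10 mol %) in MeNO2/CH2Cl2 at 23 °C, an SN1 Friedel–Crafts benzylation, to give (2S)-6,8-bis[2-(benzyloxy)benzyl]-5,7-dihydroxy-2-phenylchroman-4-one F4. Hydrogenolysis of both benzyl ethers (H2, 1 atm, palladium on carbon (Pd/C), EtOAc, 23 °C) gives 13.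

## Further compounds

F1 | step 3 | methyl 3-oxo-4-[(2S)-4-oxo-2-phenyl-3,4-dihydro-2H-pyran-6-yl]butanoate | O=C1C[C@@H](c2ccccc2)OC(CC(=O)CC(=O)OC)=C1
F2 | step 2 | ethyl (3S)-3-[(tert-butyldimethylsilyl)oxy]-3-phenylpropanoate | CC(C)(C)[Si](C)(C)O[C@@H](CC(=O)OCC)c1ccccc1
F3 | step 2 | 6-[(6S)-6-[(tert-butyldimethylsilyl)oxy]-2,4-dioxo-6-phenylhexyl]-2,2-dimethyl-4H-1,3-dioxin-4-one | CC(C)(C)[Si](C)(C)O[C@@H](CC(=O)CC(=O)CC1=CC(=O)OC(C)(C)O1)c1ccccc1
F4 | step 4 | (2S)-6,8-bis[2-(benzyloxy)benzyl]-5,7-dihydroxy-2-phenylchroman-4-one | O=C1C[C@@H](c2ccccc2)Oc2c(Cc3ccccc3OCc3ccccc3)c(O)c(Cc3ccccc3OCc3ccccc3)c(O)c21
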